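The cyclohexene ring C4a–C5–C6–C7–C8–C8a, oxygenated on every sp3 carbon and fused to the γ-pyranone at C4a=C8a, is read as a disguised furan: C5 and C8 are the furan α-carbons, C7–OAr the substituent of a 3-aryloxyfuran. An asymmetric Diels–Alder reaction of this furan (already carrying the aromatic chromone) with a homochiral 5-sulfinyl-4-pyranone, followed in situ by sulfoxide elimination, forms C4a–C5 and C8a–C8, joins both chromone units and sets C5 and C8. exo-Hydroboration then installs C6–OH and C7–H, and acid-induced opening of the oxygen bridge at C5 by the tethered 7'-phenol, with inversion, closes the bridged dioxepine.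

Key step: step 8

Remark on locants: both units are numbered as chromones (O1, C2, C3, C4, C4a, C5–C8, C8a); primed locants refer to the aromatic chromone unit.
Remark on the chemistry: the sense of induction in step 8 is assigned from the chelate model (ZnBr2 bridging the sulfinyl and C4 carbonyl oxygens, endo approach of the furan anti to the p-tolyl group); should the opposite sense prevail, the same route is run from the enantiomeric sulfoxide.

Step 1
Reactants: 1 1-(2-hydroxy-4,5-dimethoxyphenyl)ethan-1-one; 2 ethyl 3-phenylpropanoate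
Product: 3 1-(2-hydroxy-4,5-dimethoxyphenyl)-5-phenylpentane-1,3-dione
Conditions: NaH (3.5 equiv), THF, reflux; then aq HCl
Reagents that add atoms: none
Why: Claisen condensation in which the enolate of the phenoxide-masked acetophenone attacks the ester and the β-diketone is withdrawn from the equilibrium as its enolate; no stereocenter is formed.

Step 2
Reactants: 3 1-(2-hydroxy-4,5-dimethoxyphenyl)-5-phenylpentane-1,3-dione
Product: 5 6,7-dihydroxy-2-(2-phenylethyl)-4H-chromen-4-one, via dimethoxychromone 4 (not isolated)
Conditions: 48% aq HBr, AcOH, 120 °C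
Reagents that add atoms: none
Why: acid-catalysed cyclodehydration of the o-hydroxyaryl β-diketone gives chromone 4, whose two aryl methyl ethers are then cleaved by SN2 attack of bromide at methyl, the phenethyl chain and the pyranone being inert.

Step 3
Reactants: 5 6,7-dihydroxy-2-(2-phenylethyl)-4H-chromen-4-one
Product: 6 6-hydroxy-7-[(4-methoxyphenyl)methoxy]-2-(2-phenylethyl)-4H-chromen-4-one
Conditions: 4-MeOC6H4CH2Cl (1.05 equiv), K2CO3 (1.1 equiv), DMF, 0 °C → rt
Reagents that add atoms: 4-methoxybenzyl chloride COc1ccc(CCl)cc1
Why: Williamson etherification in which the 7-OH, conjugated with the C4 carbonyl and therefore the more acidic phenol, is deprotonated and alkylated in preference to the 6-OH when one equivalent of weak base is used.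

Step 4
Reactants: 6 6-hydroxy-7-[(4-methoxyphenyl)methoxy]-2-(2-phenylethyl)-4H-chromen-4-one; 7 3-bromofuran
Product: 8 6-(furan-3-yloxy)-7-[(4-methoxyphenyl)methoxy]-2-(2-phenylethyl)-4H-chromen-4-one
Conditions: CuI (10 mol %), picolinic acid (20 mol %), K3PO4 (2 equiv), DMSO, 90 °C, sealed tube
Reagents that add atoms: none
Why: Ullmann-type copper-catalysed C–O coupling of a hindered phenol with a heteroaryl bromide, tolerated by the benzylic ether and the chromone, should give the aryl 3-furyl ether, an electron-rich 3-oxyfuran diene.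

Step 5
Reactants: 9 (S)-methyl p-tolyl sulfoxide; 10 N-methoxy-N-methylacetamide
Product: 11 (S)-1-[(4-methylphenyl)sulfinyl]propan-2-one
Conditions: LiN(i-Pr)2 (1.1 equiv), THF, −78 °C; then 10, −78 → 0 °C; aq NH4Cl
Reagents that add atoms: none
Why: acylation of the α-lithiated sulfoxide by the Weinreb amide, whose chelated tetrahedral intermediate prevents over-addition, leaves the sulfur stereocenter untouched (descriptor S retained).

Step 6
Reactants: 11 (S)-1-[(4-methylphenyl)sulfinyl]propan-2-one; 12 N,N-dimethylformamide dimethyl acetal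
Product: 13 4-(dimethylamino)-3-[(R)-(4-methylphenyl)sulfinyl]but-3-en-2-one
Conditions: toluene, 60 °C
Reagents that add atoms: none
Why: Knoevenagel-type aminomethylenation at the methylene flanked by sulfinyl and carbonyl groups, the most acidic C–H position, gives the push–pull enaminone; the sulfur descriptor changes from S to R only because the substituent priorities change.

Step 7
Reactants: 13 4-(dimethylamino)-3-[(R)-(4-methylphenyl)sulfinyl]but-3-en-2-one; 14 3-(4-methoxyphenyl)propanoyl chloride
Product: 16 2-[2-(4-methoxyphenyl)ethyl]-5-[(R)-(4-methylphenyl)sulfinyl]-4H-pyran-4-one, via diketone 15 (not isolated)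
Conditions: LiN(SiMe3)2 (2.1 equiv), THF, −78 °C; then 14; then CF3CO2H, CH2Cl2, rt
Reagents that add atoms: none
Why: kinetic enolisation of the acetyl methyl group and Claisen-type C-acylation give diketone 15, and acid then induces 6-endo addition of the enol oxygen to the enaminone carbon with loss of dimethylamine, the standard enaminone route to 2-substituted 4-pyranones, with sulfur as a spectator.

Step 8
Reactants: 16 2-[2-(4-methoxyphenyl)ethyl]-5-[(R)-(4-methylphenyl)sulfinyl]-4H-pyran-4-one; 8 6-(furan-3-yloxy)-7-[(4-methoxyphenyl)methoxy]-2-(2-phenylethyl)-4H-chromen-4-one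
Product: 18 (5R,8S)-2-[2-(4-methoxyphenyl)ethyl]-7-{[7-(4-methoxybenzyloxy)-4-oxo-2-(2-phenylethyl)-4H-chromen-6-yl]oxy}-5,8-dihydro-5,8-epoxy-4H-chromen-4-one, via sulfinyl cycloadduct 17 (not isolated)
Conditions: ZnBr2 (1.5 equiv), CH2Cl2, −40 → 0 °C; then Et3N (3 equiv), 25–40 °C
Reagents that add atoms: none
Why: ZnBr2 binds the sulfinyl and C4 carbonyl oxygens of 16 in a six-membered chelate, which raises the electrophilicity of C8a and holds the p-tolyl group over one face of the C4a=C8a bond, so that furan 8 adds across this bond in a polar, asynchronous Diels–Alder reaction (furan C2, the enol-ether β-carbon, to C8a; furan C5 to C4a) to give 17, whose β-keto sulfoxide then loses 4-methylbenzenesulfenic acid by thermal syn-elimination (sulfinyl group and H-8a are cis) and restores the pyranone. The closest known reaction type is the tandem Diels–Alder/sulfoxide elimination of homochiral α-sulfinyl enones and quinones, in which the sulfinyl group serves as a chiral alkyne equivalent, combined with the endo-selective cycloadditions of 3-alkoxyfurans. The carbocycle C4a–C5–C6–C7–C8–C8a, and with it the 7-oxabicyclo[2.2.1]heptadiene, is closed by intermolecular suprafacial [4+2] cycloaddition, the oxygen bridge being the furan oxygen. C5 and C8 are created together: their relative configuration is fixed by the furan ring, and their absolute configuration (5R,8S) should follow from addition to the face anti to the p-tolyl group of the (R)-sulfoxide chelate in an endo orientation (pyranone ring under furan C3–C4), while the stereocenters at C4a and C8a of 17 are erased by the elimination. The step needs regioselectivity, secured by the matched polarisation of the 3-aryloxyfuran (nucleophilic at C2) and the pyranone (electrophilic at C8a); chemoselectivity for the sulfinyl-bearing double bond, secured because only that bond is chelate-activated; and combined facial and endo selectivity, secured by the sulfur stereocenter and the kinetic endo preference of 3-oxyfurans at low temperature, with Et3N buffering the sulfenic acid so that the acid-labile oxanorbornadiene is not aromatised.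

Step 9
Reactants: 18 (5R,8S)-oxanorbornadiene-fused pyranone
Product: 19 (5S,6S,7R,8S)-6-hydroxy-2-[2-(4-methoxyphenyl)ethyl]-7-{[7-(4-methoxybenzyloxy)-4-oxo-2-(2-phenylethyl)-4H-chromen-6-yl]oxy}-5,6,7,8-tetrahydro-5,8-epoxy-4H-chromen-4-one
Conditions: BH3·THF (1.1 equiv), THF, −20 → 0 °C; then NaBO3·4H2O, THF/H2O, rt
Reagents that add atoms: sodium perborate [Na+].[Na+].O[B-]1(O)OO[B-](O)(O)OO1
Why: hydroboration–oxidation, in which the strained enol ether C6=C7 reacts far faster than the vinylogous-ester carbonyls, boron adds to C6 (the enol-ether β-carbon) and hydrogen to C7 from the exo face next to the oxygen bridge, and oxidation with retention should give the exo C6–OH (6S) and thereby the endo C7–O-aryl group (7R), perborate avoiding the basic peroxide that could epoxidise the pyranones.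

Step 10
Reactants: 19 (5S,6S,7R,8S)-exo-alcohol
Product: 21 (+)-4'-methoxyaquisinenone G (5R,6S,7R,8S), via free phenol 20 (not isolated)
Conditions: CF3CO2H (10 equiv), C6HMe5 (5 equiv), CH2Cl2/(CF3)2CHOH 4:1, 0 °C → rt; aq NaHCO3
Reagents that add atoms: none
Why: acid cleaves the 4-methoxybenzyl ether (cation scavenged by pentamethylbenzene) and ionises the C5–O bond of the protonated bridge to the cation stabilised by O1 through C8a=C4a (the C8–O bond next to electron-poor C8a stays intact), and the 7'-phenol, held under the ring by the endo C7–O–aryl link, captures C5 on the face opposite to the departing oxygen in an SN1-type transannular etherification, so that C5 is inverted to R, C8–OH is released with retention and the bridged dioxepine closes.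

Compound list
1 | 1-(2-hydroxy-4,5-dimethoxyphenyl)ethan-1-one | CC(=O)c1cc(OC)c(OC)cc1O | starting material
2 | ethyl 3-phenylpropanoate | CCOC(=O)CCc1ccccc1 | starting material
3 | 1-(2-hydroxy-4,5-dimethoxyphenyl)-5-phenylpentane-1,3-dione | COc1cc(O)c(cc1OC)C(=O)CC(=O)CCc1ccccc1 | intermediate
4 | 6,7-dimethoxy-2-(2-phenylethyl)-4H-chromen-4-one | COc1cc2oc(CCc3ccccc3)cc(=O)c2cc1OC | intermediate (not isolated)
5 | 6,7-dihydroxy-2-(2-phenylethyl)-4H-chromen-4-one | Oc1cc2oc(CCc3ccccc3)cc(=O)c2cc1O | intermediate
6 | 6-hydroxy-7-[(4-methoxyphenyl)methoxy]-2-(2-phenylethyl)-4H-chromen-4-one | COc1ccc(COc2cc3oc(CCc4ccccc4)cc(=O)c3cc2O)cc1 | intermediate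
7 | 3-bromofuran | Brc1ccoc1 | starting material
8 | 6-(furan-3-yloxy)-7-[(4-methoxyphenyl)methoxy]-2-(2-phenylethyl)-4H-chromen-4-one | COc1ccc(COc2cc3oc(CCc4ccccc4)cc(=O)c3cc2Oc2ccoc2)cc1 | intermediate
9 | (S)-(−)-methyl p-tolyl sulfoxide | C[S@](=O)c1ccc(C)cc1 | starting material
10 | N-methoxy-N-methylacetamide | CON(C)C(C)=O | starting material
11 | (S)-1-[(4-methylphenyl)sulfinyl]propan-2-one | CC(=O)C[S@](=O)c1ccc(C)cc1 | intermediate
12 | N,N-dimethylformamide dimethyl acetal | COC(OC)N(C)C | starting material
13 | 4-(dimethylamino)-3-[(R)-(4-methylphenyl)sulfinyl]but-3-en-2-one (C=C geometry not defined and of no consequence) | CC(=O)C(=CN(C)C)[S@](=O)c1ccc(C)cc1 | intermediate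
14 | 3-(4-methoxyphenyl)propanoyl chloride | COc1ccc(CCC(Cl)=O)cc1 | starting material
15 | 1-(dimethylamino)-7-(4-methoxyphenyl)-2-[(R)-(4-methylphenyl)sulfinyl]hept-1-ene-3,5-dione | COc1ccc(CCC(=O)CC(=O)C(=CN(C)C)[S@](=O)c2ccc(C)cc2)cc1 | intermediate (not isolated)
16 | 2-[2-(4-methoxyphenyl)ethyl]-5-[(R)-(4-methylphenyl)sulfinyl]-4H-pyran-4-one | COc1ccc(CCc2cc(=O)c(co2)[S@](=O)c2ccc(C)cc2)cc1 | intermediate
17 | endo cycloadduct: cis-fused 4a-[(R)-p-tolylsulfinyl]-4a,5,8,8a-tetrahydro-5,8-epoxychromen-4-one with the 7-aryloxy enol ether; sulfinyl group and H-8a exo (on the side of the oxygen bridge); C5 and C8 arranged as in 18 | COc1ccc(CCC2=CC(=O)[C@]3([S@](=O)c4ccc(C)cc4)[C@H](O2)[C@H]4O[C@@H]3C=C4Oc3cc4c(=O)cc(CCc5ccccc5)oc4cc3OCc3ccc(OC)cc3)cc1 | intermediate (not isolated)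
18 | (5R,8S)-2-[2-(4-methoxyphenyl)ethyl]-7-{[7-(4-methoxybenzyloxy)-4-oxo-2-(2-phenylethyl)-4H-chromen-6-yl]oxy}-5,8-dihydro-5,8-epoxy-4H-chromen-4-one | COc1ccc(CCc2cc(=O)c3c(o2)[C@H]2O[C@@H]3C=C2Oc2cc3c(=O)cc(CCc4ccccc4)oc3cc2OCc2ccc(OC)cc2)cc1 | intermediate
19 | (5S,6S,7R,8S)-6-hydroxy-2-[2-(4-methoxyphenyl)ethyl]-7-{[7-(4-methoxybenzyloxy)-4-oxo-2-(2-phenylethyl)-4H-chromen-6-yl]oxy}-5,6,7,8-tetrahydro-5,8-epoxy-4H-chromen-4-one (6-OH exo, 7-aryloxy endo) | COc1ccc(CCc2cc(=O)c3c(o2)[C@H]2O[C@@H]3[C@H](O)[C@H]2Oc2cc3c(=O)cc(CCc4ccccc4)oc3cc2OCc2ccc(OC)cc2)cc1 | intermediate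
20 | (5S,6S,7R,8S)-6-hydroxy-7-{[7-hydroxy-4-oxo-2-(2-phenylethyl)-4H-chromen-6-yl]oxy}-2-[2-(4-methoxyphenyl)ethyl]-5,6,7,8-tetrahydro-5,8-epoxy-4H-chromen-4-one | COc1ccc(CCc2cc(=O)c3c(o2)[C@H]2O[C@@H]3[C@H](O)[C@H]2Oc2cc3c(=O)cc(CCc4ccccc4)oc3cc2O)cc1 | intermediate (not isolated)
21 | (+)-4'-methoxyaquisinenone G, (5R,6S,7R,8S): 5-O and 7-O bridged by the 7'- and 6'-oxygens of the aromatic chromone, 6-OH and 8-OH on the opposite face | COc1ccc(CCc2cc(=O)c3c(o2)[C@@H](O)[C@@H]2Oc4cc5c(=O)cc(CCc6ccccc6)oc5cc4O[C@H]3[C@@H]2O)cc1 | target

Total step count: 10. Longest linear sequence: 7 steps (steps 1, 2, 3, 4, 8, 9, 10); the second branch (steps 5, 6, 7) joins at step 8.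

Steps most likely to fail

Step 8. The cycloaddition of the push–pull pyranone may be slow, and π-facial or endo control may be incomplete. Either lowers the enantiomeric purity of 18, because endo and exo addition to the same face lead to opposite enantiomers once the sulfoxide is eliminated. Lewis-acid-induced opening of the oxygen bridge with aromatisation is a further drain. The fallback gives up auxiliary control as the only source of enantiopurity. The cycloaddition is then run for throughput (no Lewis acid, 12 kbar, CH2Cl2, rt, then Et3N) and the scalemic material is taken through step 9. The fallback proper sets out from alcohol 19 of insufficient enantiomeric purity and uses lipase-catalysed kinetic resolution, a known method for secondary alcohols (Burkholderia cepacia lipase, vinyl acetate, t-BuOMe, 30 °C). By the empirical size rule for lipases it should acetylate the (6R)-antipode to the acetate of ent-19 F1, which is removed by chromatography. The unreacted alcohol comes back to the route as enantiopure 19.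

Step 10. The C5 cation may undergo a 1,2-hydride shift from C6 (giving a 6-ketone), may lose a proton with subsequent aromatisation of the carbocycle, or the product may re-ionise at C5. The fallback sets out from 19 and comes back at 21. The C6 hydroxyl is first acetylated (Ac2O, pyridine, DMAP, CH2Cl2) to the 6-O-acetate of 19 F2. The acid treatment of step 10 then removes the benzylic ether to give the phenol acetate F3, which is not isolated. The acetoxy group should capture the C5 cation on the bridge face as a cis-fused 1,3-dioxolan-2-ylium ion, which cannot undergo the hydride shift. The phenol opens this ion at C5 from the opposite face (neighbouring-group participation as in 1,2-trans glycosylation) to give the 6-O-acetyl derivative of 21 F4. K2CO3 in MeOH at 0 °C then removes the acetate and gives 21.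

Step 4. Oxidative addition of the electron-rich 3-bromofuran may be slow and copper may be sequestered by the ortho-dioxygenated phenol, so that the volatile bromide is lost or decomposes before coupling. The fallback sets out from 6 and comes back at 8. It is an oxidative Chan–Lam coupling of 6 with furan-3-ylboronic acid (Cu(OAc)2, pyridine, 4 Å molecular sieves, CH2Cl2, air, rt). This forms the same C–O bond from a nucleophilic furan partner at room temperature and makes no compound beyond those of the list (entry F0).

Further compounds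
F1 | step 8 | 6-O-acetate of the enantiomer of 19 (5R,6R,7S,8R) | COc1ccc(CCc2cc(=O)c3c(o2)[C@@H]2O[C@H]3[C@@H](OC(C)=O)[C@@H]2Oc2cc3c(=O)cc(CCc4ccccc4)oc3cc2OCc2ccc(OC)cc2)cc1
F2 | step 10 | 6-O-acetate of 19 | COc1ccc(CCc2cc(=O)c3c(o2)[C@H]2O[C@@H]3[C@H](OC(C)=O)[C@H]2Oc2cc3c(=O)cc(CCc4ccccc4)oc3cc2OCc2ccc(OC)cc2)cc1
F3 | step 10 | 6-O-acetate of 20 (free 7'-phenol, not isolated) | COc1ccc(CCc2cc(=O)c3c(o2)[C@H]2O[C@@H]3[C@H](OC(C)=O)[C@H]2Oc2cc3c(=O)cc(CCc4ccccc4)oc3cc2O)cc1
F4 | step 10 | 6-O-acetyl derivative of 21 | COc1ccc(CCc2cc(=O)c3c(o2)[C@@H](O)[C@@H]2Oc4cc5c(=O)cc(CCc6ccccc6)oc5cc4O[C@H]3[C@@H]2OC(C)=O)cc1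
F0 | step 4 | none | none
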